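**Retrosynthetic overview** (numbering used throughout: ring A C1(OAc)–C2(OBz)–C3(CH3)–C4(H)–C5(CH3)2–C6(OBz); ring B C3–C4–C7H2–C8(OAc)–C9(OH)–C10(H); ring C C9–C11(=O)–C12H2–C13H=C14(CH3)–C15H2–C16(=O)–C10)
1. Ring C is closed last by ring-closing metathesis (C13=C14) of an allyl ketone on C9 and a methallyl ketone on C10; C8–OAc and C9–OH come from a C11-carbinol-directed epoxidation of C8=C9 and acetate opening at C8.
2. Ring A is closed before that by ring-closing metathesis (C1=C2) and C6–OH-directed cis-dihydroxylation; the C6 stereocentre and its oxygen come from (S)-pantolactone.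
3. Ring B is formed first: oxidative dearomatisation of a catechol monoether to a masked o-benzoquinone and intramolecular Diels–Alder reaction with the tethered (E)-enal make C4–C7 and C3–C10; the extra ketal carbon (Cx) is then excised by periodate cleavage and decarboxylation.
4. Enabling feature: C7–C8–C9–C10 of ring B plus the C16 carbonyl carbon are five contiguous ring carbons of 3,4-dihydroxybenzaldehyde (C11 is its formyl carbon), and the C6 oxygen of ring A lies three atoms from C4, so it can be the ketal tether that holds the C3=C4 alkene under the diene.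

Key step: step 9

Remark: β is the face of ring B that carries the C3 methyl group; (R)-TRIP is assumed to give the (R)-carbinol in step 2 (otherwise its antipode is used); (S)-pantolactone is taken as commercial.

Step 1
Reactants: 1 (S)-pantolactone; 2 3,4-dihydroxybenzaldehyde
Product: 4 (3R)-3-(4-formyl-2-hydroxyphenoxy)-4,4-dimethyloxolan-2-one, via pantolactone triflate 3 (not isolated)
Conditions: Tf2O, pyridine, CH2Cl2, −20 °C; then 2, K2CO3 (1.0 equiv), DMF, 0 °C → rt
Reagents that add atoms: none
Why: Triflation followed by SN2 displacement (Williamson-type etherification) by the more acidic para-phenoxide should invert the carbinol centre to (R) and leave the meta-hydroxyl free.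

Step 2
Reactants: 4
Product: 5 (3R)-3-{2-hydroxy-4-[(1R)-1-hydroxybut-3-enyl]phenoxy}-4,4-dimethyloxolan-2-one
Conditions: allylB(pin), (R)-TRIP (5 mol %), toluene, −30 °C
Reagents that add atoms: allylboronic acid pinacol ester, C=CCB1OC(C)(C)C(C)(C)O1
Why: Chiral phosphoric acid-catalysed allylboration of the aryl aldehyde should set the (R)-carbinol (C11) by catalyst control; this centre later steers the epoxidation of step 20 and is erased in step 22.

Step 3
Reactants: 5
Product: 6 bis(triisopropylsilyl) ether of 5 (phenol and C11 carbinol silylated)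
Conditions: i-Pr3SiOTf (2.4 equiv), 2,6-lutidine, CH2Cl2, 0 °C
Reagents that add atoms: triisopropylsilyl trifluoromethanesulfonate, CC(C)[Si](OS(=O)(=O)C(F)(F)F)(C(C)C)C(C)C
Why: Silyl triflate silylation should protect both hydroxyl groups, the aryl ether being the one that fluoride removes selectively in step 8.

Step 4
Reactants: 6
Product: 7 lactol of 6 (oxolan-2-ol, mixture of anomers)
Conditions: i-Bu2AlH (1.2 equiv), toluene, −78 °C
Reagents that add atoms: none
Why: Half-reduction of the γ-lactone should stop at the lactol because the tetrahedral aluminate is stable at −78 °C.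

Step 5
Reactants: 7
Product: 8 (3S)-2,2-dimethyl-3-{4-[(1R)-1-(triisopropylsilyloxy)but-3-enyl]-2-(triisopropylsilyloxy)phenoxy}pent-4-yn-1-ol
Conditions: dimethyl (1-diazo-2-oxopropyl)phosphonate, K2CO3, MeOH, 0 °C → rt
Reagents that add atoms: dimethyl (1-diazo-2-oxopropyl)phosphonate, COP(=O)(OC)C(=[N+]=[N-])C(C)=O
Why: Ohira–Bestmann (Seyferth–Gilbert) homologation of the open hydroxy-aldehyde form should give the terminal alkyne (a masked C1 vinyl group that cannot act as a tethered dienophile) and free the neopentyl alcohol at C4.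

Step 6
Reactants: 8
Product: 9 (3S)-2,2-dimethyl-3-(aryloxy)pent-4-ynal (aryl as in 8)
Conditions: Dess–Martin periodinane, NaHCO3, CH2Cl2, rt
Reagents that add atoms: none
Why: Dess–Martin oxidation of the primary neopentyl alcohol should give the non-enolisable aldehyde without touching alkyne, alkene or silyl ethers.

Step 7
Reactants: 9
Product: 10 (2E,5S)-2,4,4-trimethyl-5-(aryloxy)hept-2-en-6-ynal (aryl as in 8)
Conditions: Ph3P=C(CH3)CHO, toluene, 100 °C
Reagents that add atoms: 2-(triphenylphosphoranylidene)propanal, CC(C=O)=P(c1ccccc1)(c1ccccc1)c1ccccc1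
Why: Wittig olefination with the stabilised ylide should give the (E)-2-methyl enal (formyl trans to the quaternary carbon), the geometry that later places C2 and C5 trans on ring B.

Step 8
Reactants: 10
Product: 11 (2E,5S)-5-{2-hydroxy-4-[(1R)-1-(triisopropylsilyloxy)but-3-enyl]phenoxy}-2,4,4-trimethylhept-2-en-6-ynal
Conditions: Bu4NF (1.05 equiv), THF, −20 °C
Reagents that add atoms: none
Why: Fluoride should cleave the aryl silyl ether much faster than the hindered secondary alkyl silyl ether, liberating only the phenol.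

Step 9
Reactants: 11
Product: 13 tricyclic cycloadduct: bicyclo[2.2.2]oct-5-en-2-one (C16 ketone, bridgeheads C10 and C7, C8=C9) with methoxy ketal carbon Cx linked through oxygen to C6 (oxane ring C7–Cx–O–C6–C5–C4), C3 bearing CH3 and CHO, C6 bearing ethynyl, C9 bearing the (R)-1-(triisopropylsilyloxy)but-3-enyl group, via masked o-benzoquinone 12 (not isolated)
Conditions: PhI(OAc)2 (1.1 equiv), MeOH (10 equiv), CH2Cl2 (5 mM), 0 °C; then toluene, 80 °C
Reagents that add atoms: methanol, CO
Why: PhI(OAc)2 oxidises the phenol and methanol adds to the ring carbon that already carries the C6–O ether, giving the mixed-ketal 6,6-dialkoxycyclohexa-2,4-dienone 12, whose C10=C9–C8=C7 diene then adds to the tethered (E)-C3=C4 alkene in an intramolecular [4+2] cycloaddition that forms C4–C7 and C3–C10; the closest known reaction type is the oxidative dearomatisation of 2-alkoxyphenols to masked o-benzoquinones followed by intramolecular Diels–Alder reaction with an alkene tethered through a ketal oxygen. Ring B (C3–C4–C7–C8–C9–C10) closes as the new cyclohexene of a type 1 intramolecular Diels–Alder reaction inside a bicyclo[2.2.2]octenone, together with the six-membered oxacycle C7–Cx–O–C6–C5–C4 formed by the three-atom tether, which fixes the regiochemistry. C3 (quaternary) and C4 follow from suprafacial addition to the (E)-alkene, and C10 and C7 from the tether, which forces C5 toward the ketal bridge so that the C3 methyl group ends up cis and the formyl group trans to C16, as the target requires. The absolute configuration comes from C6: only the ketal epimer whose tether reaches a chair-like transition state with the ethynyl group equatorial should cyclise readily, so the (S)-centre selects one face of the diene. The step needs chemoselectivity for the trisubstituted enal over the other π-systems and over dimerisation of 12: the ethynyl group cannot span the diene from its one-carbon tether, the allyl group is attached to the diene itself, and high dilution together with the gem-dimethyl group in the tether should favour the intramolecular path.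

Step 10
Reactants: 13
Product: 14 cycloadduct with vinyl in place of ethynyl on C6
Conditions: H2 (1 atm), Pd/CaCO3 poisoned with Pb(OAc)2 (Lindlar catalyst), quinoline, EtOAc, rt
Reagents that add atoms: none
Why: Lindlar semihydrogenation should reduce only the terminal alkyne, unmasking the C1 vinyl group once it can no longer compete as a dienophile.

Step 11
Reactants: 14
Product: 15 cycloadduct with vinyl groups on C3 and C6
Conditions: Ph3PCH3Br, KN(SiMe3)2, THF, 0 °C
Reagents that add atoms: methyltriphenylphosphonium bromide, C[P+](c1ccccc1)(c1ccccc1)c1ccccc1.[Br-]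
Why: Wittig methylenation should take the aldehyde in preference to the hindered, non-enolisable bridged ketone and turn C2 into the second vinyl group for ring A.

Step 12
Reactants: 15
Product: 16 tertiary carbinol: C16(OH)(2-methylallyl), methallyl group on the side of the C8=C9 bridge
Conditions: CH2=C(CH3)CH2MgCl (1.5 equiv), THF, −78 °C
Reagents that add atoms: 2-methylallylmagnesium chloride, CC(=C)C[Mg]Cl
Why: Grignard 1,2-addition to the only carbonyl group should install C15–C14 of ring C, approach occurring past the alkene bridge; the new centre is lost in step 13.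

Step 13
Reactants: 16
Product: 18 ring B keto acid: cyclohexene with C10–C(=O)CH2C(CH3)=CH2, C7–CO2H, C3(CH3)(vinyl) and C4–C(CH3)2–CH(OH)–CH=CH2, via α-hydroxy ketone 17 (not isolated)
Conditions: H5IO6 (3 equiv), THF–H2O (4:1), 0 °C → rt
Reagents that add atoms: water, O
Why: Acidic hydrolysis of the mixed ketal should free the C6 hydroxyl and unveil an α-hydroxy ketone, which periodic acid cleaves (glycol-type cleavage) into the C16 ketone and the C7 carboxylic acid, opening the bicycle to ring B.

Step 14
Reactants: 18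
Product: 19 keto alcohol with C7H2 (carboxyl group removed)
Conditions: 9-mesityl-10-phenylacridinium tetrafluoroborate (5 mol %), PhSSPh (10 mol %), i-Pr2NEt (20 mol %), CF3CH2OH, 450 nm LEDs, rt
Reagents that add atoms: none
Why: Photoredox hydrodecarboxylation should oxidise the carboxylate, lose CO2 to the C7–C8–C9 allyl radical and deliver hydrogen from the thiol to the less hindered C7 terminus, keeping the trisubstituted C8=C9 alkene.

Step 15
Reactants: 19
Product: 20 trans-fused bicyclic dienol: ring A cyclohexene (C1=C2, C6–OH) fused to ring B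
Conditions: RuCl2(PCy3)2(=CHPh) (first-generation Grubbs catalyst, 10 mol %), CH2Cl2 (2 mM), 40 °C
Reagents that add atoms: none
Why: Ring-closing metathesis of the two vinyl groups (diequatorial on ring B, hence trans ring fusion) to a six-membered ring should outrun any reaction of the 1,1-disubstituted methallyl olefin with this catalyst.

Step 16
Reactants: 20
Product: 22 all-cis C1,C2,C6-triol, via osmate ester 21 (not isolated)
Conditions: OsO4 (1.05 equiv), TMEDA (1.1 equiv), CH2Cl2, −78 °C; then aq. Na2SO3, THF, rt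
Reagents that add atoms: osmium tetroxide, O=[Os](=O)(=O)=O
Why: Hydroxyl-directed (Donohoe) dihydroxylation should deliver both oxygens syn to the hydrogen-bonded allylic C6–OH, on the face remote from the axial methyl groups on C3 and C5, setting C1 and C2 and sparing the undirected alkenes.

Step 17
Reactants: 22
Product: 23 C1 monoacetate of 22
Conditions: Ac2O (1.1 equiv), pyridine, CH2Cl2, −20 °C
Reagents that add atoms: acetic anhydride, CC(=O)OC(C)=O
Why: The C1 hydroxyl is the only equatorial, non-neopentyl alcohol and should be acetylated selectively.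

Step 18
Reactants: 23
Product: 24 C1 acetate, C2 and C6 dibenzoate (C11 silyl ether retained)
Conditions: PhC(O)OTf (3 equiv), pyridine, CH2Cl2, −78 → 0 °C
Reagents that add atoms: benzoyl trifluoromethanesulfonate, O=C(OS(=O)(=O)C(F)(F)F)c1ccccc1
Why: Benzoyl triflate should acylate the two hindered axial hydroxyl groups at low temperature, where acetyl migration and enolisation of the β,γ-unsaturated ketone are slow.

Step 19
Reactants: 24
Product: 25 C11 allylic alcohol
Conditions: HF·pyridine, pyridine, THF, 0 °C → rt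
Reagents that add atoms: none
Why: Buffered HF should remove the secondary silyl ether without touching the esters or the ketone.

Step 20
Reactants: 25
Product: 26 8β,9β-epoxy C11 alcohol
Conditions: VO(acac)2 (5 mol %), t-BuOOH (1.5 equiv), CH2Cl2, 0 °C → rt
Reagents that add atoms: tert-butyl hydroperoxide, CC(C)(C)OO
Why: Vanadium-catalysed hydroxyl-directed epoxidation should be selective for the allylic C8=C9 alkene and, with C10 geminal to the carbinol, should pass through the A(1,2)-minimised transition state that delivers oxygen from the (R)-carbinol to the β face (erythro selectivity).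

Step 21
Reactants: 26
Product: 27 C8 α-acetate, C9 β-hydroxyl, C11 carbinol
Conditions: Ti(OiPr)4 (1.5 equiv), AcOH (3 equiv), CH2Cl2, rt
Reagents that add atoms: acetic acid, CC(=O)O
Why: Titanium-mediated opening of the 2,3-epoxy alcohol should occur at the epoxide carbon remote from the carbinol (C8) with inversion, giving the trans-diaxial C8–OAc/C9–OH pair.

Step 22
Reactants: 27
Product: 28 C11 ketone (allyl ketone on C9, methallyl ketone on C10)
Conditions: Dess–Martin periodinane, NaHCO3, CH2Cl2, 0 °C
Reagents that add atoms: none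
Why: Dess–Martin oxidation should convert the secondary C11 carbinol into the ketone and leave the tertiary C9 hydroxyl untouched.

Step 23
Reactants: 28
Product: 29 CNP0214674.2 (target)
Conditions: RuCl2(H2IMes)(=CH-C6H4-2-OiPr) (second-generation Hoveyda–Grubbs catalyst, 15 mol %), 1,4-benzoquinone (30 mol %), toluene (1 mM), 80 °C
Reagents that add atoms: none
Why: Ring-closing metathesis of the allyl and methallyl ketones, held trans-diequatorial on ring B, should close the eight-membered ring with the ring-enforced (Z)-trisubstituted C13=C14 alkene; benzoquinone suppresses olefin migration.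

**Compound list**
1 | (S)-pantolactone, (3S)-3-hydroxy-4,4-dimethyloxolan-2-one | CC1(C)COC(=O)[C@H]1O | starting material
2 | 3,4-dihydroxybenzaldehyde | O=Cc1ccc(O)c(O)c1 | starting material
3 | (S)-pantolactone triflate (not isolated) | CC1(C)COC(=O)[C@H]1OS(=O)(=O)C(F)(F)F | intermediate
4 | (3R)-3-(4-formyl-2-hydroxyphenoxy)-4,4-dimethyloxolan-2-one | CC1(C)COC(=O)[C@@H]1Oc1ccc(C=O)cc1O | intermediate
5 | (3R)-3-{2-hydroxy-4-[(1R)-1-hydroxybut-3-enyl]phenoxy}-4,4-dimethyloxolan-2-one | CC1(C)COC(=O)[C@@H]1Oc1ccc([C@H](O)CC=C)cc1O | intermediate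
6 | bis(triisopropylsilyl) ether of 5 | CC1(C)COC(=O)[C@@H]1Oc1ccc([C@H](O[Si](C(C)C)(C(C)C)C(C)C)CC=C)cc1O[Si](C(C)C)(C(C)C)C(C)C | intermediate
7 | lactol of 6 (anomeric mixture, anomeric centre undefined) | CC1(C)COC(O)[C@@H]1Oc1ccc([C@H](O[Si](C(C)C)(C(C)C)C(C)C)CC=C)cc1O[Si](C(C)C)(C(C)C)C(C)C | intermediate
8 | (3S)-2,2-dimethyl-3-(aryloxy)pent-4-yn-1-ol, aryl = 4-[(1R)-1-(triisopropylsilyloxy)but-3-enyl]-2-(triisopropylsilyloxy)phenyl | C#C[C@H](Oc1ccc([C@H](O[Si](C(C)C)(C(C)C)C(C)C)CC=C)cc1O[Si](C(C)C)(C(C)C)C(C)C)C(C)(C)CO | intermediate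
9 | (3S)-2,2-dimethyl-3-(aryloxy)pent-4-ynal | C#C[C@H](Oc1ccc([C@H](O[Si](C(C)C)(C(C)C)C(C)C)CC=C)cc1O[Si](C(C)C)(C(C)C)C(C)C)C(C)(C)C=O | intermediate
10 | (2E,5S)-2,4,4-trimethyl-5-(aryloxy)hept-2-en-6-ynal | C#C[C@H](Oc1ccc([C@H](O[Si](C(C)C)(C(C)C)C(C)C)CC=C)cc1O[Si](C(C)C)(C(C)C)C(C)C)C(C)(C)/C=C(\C)C=O | intermediate
11 | (2E,5S)-5-{2-hydroxy-4-[(1R)-1-(triisopropylsilyloxy)but-3-enyl]phenoxy}-2,4,4-trimethylhept-2-en-6-ynal | C#C[C@H](Oc1ccc([C@H](O[Si](C(C)C)(C(C)C)C(C)C)CC=C)cc1O)C(C)(C)/C=C(\C)C=O | intermediate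
12 | masked o-benzoquinone: 6-methoxy-6-alkoxycyclohexa-2,4-dienone, productive ketal epimer (not isolated) | O=C1C=C([C@H](O[Si](C(C)C)(C(C)C)C(C)C)CC=C)C=C[C@@]1(OC)O[C@@H](C#C)C(C)(C)/C=C(\C)C=O | intermediate
13 | tricyclic cycloadduct (C3 formyl, C6 ethynyl) | O=C[C@]1(C)[C@H]2C(C)(C)[C@H](C#C)O[C@@]3(OC)C(=O)[C@@H]1C([C@H](O[Si](C(C)C)(C(C)C)C(C)C)CC=C)=C[C@@H]23 | intermediate
14 | cycloadduct (C3 formyl, C6 vinyl) | O=C[C@]1(C)[C@H]2C(C)(C)[C@H](C=C)O[C@@]3(OC)C(=O)[C@@H]1C([C@H](O[Si](C(C)C)(C(C)C)C(C)C)CC=C)=C[C@@H]23 | intermediate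
15 | cycloadduct (C3 vinyl, C6 vinyl) | C=C[C@]1(C)[C@H]2C(C)(C)[C@H](C=C)O[C@@]3(OC)C(=O)[C@@H]1C([C@H](O[Si](C(C)C)(C(C)C)C(C)C)CC=C)=C[C@@H]23 | intermediate
16 | C16 tertiary carbinol with 2-methylallyl group | C=C[C@]1(C)[C@H]2C(C)(C)[C@H](C=C)O[C@@]3(OC)[C@](O)(CC(C)=C)[C@@H]1C([C@H](O[Si](C(C)C)(C(C)C)C(C)C)CC=C)=C[C@@H]23 | intermediate
17 | α-hydroxy ketone after ketal hydrolysis (not isolated) | C=C[C@]1(C)[C@@H](C(C)(C)[C@H](C=C)O)[C@@H]2C=C([C@H](O[Si](C(C)C)(C(C)C)C(C)C)CC=C)[C@H]1[C@@](O)(CC(C)=C)C2=O | intermediate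
18 | ring B keto acid (C7–CO2H, C16 methallyl ketone, C6–OH) | C=C[C@]1(C)[C@@H](C(C)(C)[C@H](C=C)O)[C@@H](C(=O)O)C=C([C@H](O[Si](C(C)C)(C(C)C)C(C)C)CC=C)[C@H]1C(=O)CC(C)=C | intermediate
19 | decarboxylated keto alcohol (C7H2) | C=C[C@]1(C)[C@@H](C(C)(C)[C@H](C=C)O)CC=C([C@H](O[Si](C(C)C)(C(C)C)C(C)C)CC=C)[C@H]1C(=O)CC(C)=C | intermediate
20 | ring A/ring B dienol (C1=C2, C6–OH) | C1=C[C@]2(C)[C@H](CC=C([C@H](O[Si](C(C)C)(C(C)C)C(C)C)CC=C)[C@H]2C(=O)CC(C)=C)C(C)(C)[C@H]1O | intermediate
21 | C1,C2 osmate ester of hexavalent osmium, TMEDA complex (not isolated) | CN(C)CCN(C)C.O4[C@H]1[C@@H](O[Os]4(=O)=O)[C@]2(C)[C@H](CC=C([C@H](O[Si](C(C)C)(C(C)C)C(C)C)CC=C)[C@H]2C(=O)CC(C)=C)C(C)(C)[C@H]1O | intermediate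
22 | all-cis C1,C2,C6-triol | O[C@H]1[C@@H](O)[C@]2(C)[C@H](CC=C([C@H](O[Si](C(C)C)(C(C)C)C(C)C)CC=C)[C@H]2C(=O)CC(C)=C)C(C)(C)[C@H]1O | intermediate
23 | C1 monoacetate | CC(=O)O[C@H]1[C@@H](O)[C@]2(C)[C@H](CC=C([C@H](O[Si](C(C)C)(C(C)C)C(C)C)CC=C)[C@H]2C(=O)CC(C)=C)C(C)(C)[C@H]1O | intermediate
24 | C1 acetate, C2,C6 dibenzoate, C11 silyl ether | CC(=O)O[C@H]1[C@@H](OC(=O)c2ccccc2)[C@]2(C)[C@H](CC=C([C@H](O[Si](C(C)C)(C(C)C)C(C)C)CC=C)[C@H]2C(=O)CC(C)=C)C(C)(C)[C@H]1OC(=O)c1ccccc1 | intermediate
25 | C11 allylic alcohol | CC(=O)O[C@H]1[C@@H](OC(=O)c2ccccc2)[C@]2(C)[C@H](CC=C([C@H](O)CC=C)[C@H]2C(=O)CC(C)=C)C(C)(C)[C@H]1OC(=O)c1ccccc1 | intermediate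
26 | 8β,9β-epoxy C11 alcohol | CC(=O)O[C@H]1[C@@H](OC(=O)c2ccccc2)[C@]2(C)[C@H](C[C@H]3O[C@@]3([C@H](O)CC=C)[C@H]2C(=O)CC(C)=C)C(C)(C)[C@H]1OC(=O)c1ccccc1 | intermediate
27 | C8 acetate, C9,C11-diol | CC(=O)O[C@H]1[C@@H](OC(=O)c2ccccc2)[C@]2(C)[C@H](C[C@H](OC(C)=O)[C@](O)([C@H](O)CC=C)[C@H]2C(=O)CC(C)=C)C(C)(C)[C@H]1OC(=O)c1ccccc1 | intermediate
28 | allyl ketone/methallyl ketone metathesis precursor | CC(=O)O[C@H]1[C@@H](OC(=O)c2ccccc2)[C@]2(C)[C@H](C[C@H](OC(C)=O)[C@](O)(C(=O)CC=C)[C@H]2C(=O)CC(C)=C)C(C)(C)[C@H]1OC(=O)c1ccccc1 | intermediate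
29 | CNP0214674.2 | CC(=O)O[C@H]1[C@@H](OC(=O)c2ccccc2)[C@]2(C)[C@H](C[C@H](OC(C)=O)[C@]3(O)C(=O)C/C=C(/C)CC(=O)[C@H]32)C(C)(C)[C@H]1OC(=O)c1ccccc1 | target

**Totals:** 23 steps; longest linear sequence 23 steps (from 1; 2 enters in step 1).

**Steps most likely to fail**

Step 9: bimolecular dimerisation of the dienone, and loss of the ketal epimer that cannot cyclise, may outpace the hindered intramolecular cycloaddition. The fallback sets out from 11 and blocks dimerisation with a removable bromine. Bromination para to the phenol oxygen (N-bromosuccinimide, MeCN, −20 °C) gives the bromophenol F1. The same oxidation and heating then give the C8-bromo cycloadduct F2, whose dienone is expected to dimerise far more slowly. Lindlar semihydrogenation gives the vinyl compound F3, and radical hydrodebromination (Bu3SnH, AIBN, benzene, 80 °C) returns to the route at 14.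

Step 20: oxygen delivery to the β face is opposed by the axial C3 methyl group, so the directed epoxidation may be slow or may go to the α face. The fallback sets out from 25 and uses the substrate's own α preference. Bromonium formation on the α face with N-bromosuccinimide in aqueous THF and anti attack of water at the tertiary C9 give the trans-diaxial bromohydrin F4 (C8 α-Br, C9 β-OH). Intramolecular displacement of bromide (Ag2O, CH2Cl2) then gives the β-epoxide and returns to the route at 26.

Step 23: closure of the eight-membered ring onto a 1,1-disubstituted olefin may be slow, and migration of the β,γ-double bonds into conjugation with the ketones may compete. The fallback sets out from 27 and performs the metathesis on the less sensitive homoallylic alcohol with the same catalyst, giving the ring-closed C11 alcohol F5. Dess–Martin oxidation of F5 then gives 29.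

**Further compounds**
F1 | step 9 | bromophenol: 11 with bromine para to the phenolic hydroxyl (future C8) | C#C[C@H](Oc1cc(Br)c([C@H](O[Si](C(C)C)(C(C)C)C(C)C)CC=C)cc1O)C(C)(C)/C=C(\C)C=O
F2 | step 9 | C8-bromo cycloadduct (C6 ethynyl) | O=C[C@]1(C)[C@H]2C(C)(C)[C@H](C#C)O[C@@]3(OC)C(=O)[C@@H]1C([C@H](O[Si](C(C)C)(C(C)C)C(C)C)CC=C)=C(Br)[C@@H]23
F3 | step 9 | C8-bromo cycloadduct (C6 vinyl) | O=C[C@]1(C)[C@H]2C(C)(C)[C@H](C=C)O[C@@]3(OC)C(=O)[C@@H]1C([C@H](O[Si](C(C)C)(C(C)C)C(C)C)CC=C)=C(Br)[C@@H]23
F4 | step 20 | bromohydrin: C8 α-bromide, C9 β-hydroxyl, C11 carbinol | CC(=O)O[C@H]1[C@@H](OC(=O)c2ccccc2)[C@]2(C)[C@H](C[C@H](Br)[C@](O)([C@H](O)CC=C)[C@H]2C(=O)CC(C)=C)C(C)(C)[C@H]1OC(=O)c1ccccc1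
F5 | step 23 | ring-closed C11 alcohol (target with C11 carbinol in place of the ketone) | CC(=O)O[C@H]1[C@@H](OC(=O)c2ccccc2)[C@]2(C)[C@H](C[C@H](OC(C)=O)[C@]3(O)[C@H](O)C/C=C(/C)CC(=O)[C@H]32)C(C)(C)[C@H]1OC(=O)c1ccccc1
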